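**Plan**

1. The target is a tetramer (units A, B, C, D from the top). The retrosynthesis cuts first C4 of unit B–C8 of unit C, then C4 of unit A–C6 of unit B, then O1–C2 and C3–C4 of the pyran ring of unit C together, and last C4 of unit C–C8 of unit D (aryllithium plus aldehyde).
2. Enabling feature: the pyran ring of unit C (O1–C2–C3–C4–C4a–C8a) is a chroman with the electron-rich C8 aryl of unit D on C4, an aryl group on C2 and oxygen on C3. This is the retron of an ortho-quinone methide (O1=C8a–C4a=C4) plus a Z styrene whose C3 carries boron as a masked hydroxyl.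
3. Forward, lower half: epicatechin → 8-bromide → 8-lithio species + phloroglucinaldehyde dibenzyl ether → o-hydroxybenzhydrol. Acid-triggered dehydration to the quinone methide and [4+2] with the (Z)-styrylboronate close the pyran ring of unit C; C–B oxidation gives benzylated procyanidin B2 (units C–D).
4. Forward, upper half: a bromine-capped catechin C4 electrophile is joined to C6 of bromine-capped epicatechin (units A–B), C4 of unit B is oxidised, and the dimer is joined to C8 of unit C. Deacetylation and one hydrogenolysis remove acetyl, benzyl and bromine.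
5. Stereochemistry: units A, B and D come from (+)-catechin and (−)-epicatechin. C2/C3 of unit C come from the Z alkene and retentive C–B oxidation, C4 from the exo approach, the absolute sense from a chiral Brønsted acid. Both new interflavan C4 centres arise by trans attack (acetoxy participation in unit A, axial 3-OH in unit B).

Key step: step 7

Assumption: the (R) antipode of the acid catalyst is taken as the one matched with the stereocentres of unit D for the required facial sense; if the sense proves opposite, the (S) antipode is the same reagent in mirror form.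

Abbreviations: Bn = benzyl; "Bn4" = 5,7,3',4'-tetra-O-benzyl; Bpin = 4,4,5,5-tetramethyl-1,3,2-dioxaborolan-2-yl.

**Route**

Step 1
Reactants: 1 (−)-epicatechin
Product: 2 5,7,3',4'-tetra-O-benzyl-(−)-epicatechin (2R,3R; 3-OH free)
Conditions: BnBr (4.4 equiv), K2CO3, DMF, 0 °C → rt, N2
Reagents that add atoms: benzyl bromide, BrCc1ccccc1
Why: Williamson benzylation under K2CO3 should alkylate only the four phenols, the secondary 3-OH being too weakly acidic, and leaves C2 and C3 untouched.

Step 2
Reactants: 2 Bn4-epicatechin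
Product: 3 8-bromo-5,7,3',4'-tetra-O-benzylepicatechin
Conditions: NBS (1.0 equiv), CH2Cl2, −78 °C → rt
Reagents that add atoms: N-bromosuccinimide, O=C1CCC(=O)N1Br
Why: Electrophilic aromatic bromination of benzylated flavan-3-ols goes to C8, the more accessible of the two free positions of the phloroglucinol ring.

Step 3
Reactants: 4 2,4,6-trihydroxybenzaldehyde
Product: 5 4,6-bis(benzyloxy)-2-hydroxybenzaldehyde
Conditions: BnBr (2.05 equiv), K2CO3, DMF, rt
Reagents that add atoms: benzyl bromide, BrCc1ccccc1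
Why: Williamson alkylation should take the para and one ortho hydroxyl, while the last ortho hydroxyl is held in a hydrogen bond to the formyl group and stays free.

Step 4
Reactants: 3 8-bromo-Bn4-epicatechin; 5 4,6-bis(benzyloxy)-2-hydroxybenzaldehyde
Product: 8 [4,6-bis(benzyloxy)-2-hydroxyphenyl](Bn4-epicatechin-8-yl)methanol (both carbinol epimers), via sodium phenoxide of the aldehyde 6 (not isolated), via 8-lithio lithium alkoxide 7 (not isolated)
Conditions: 5, NaH (1.05 equiv), THF, 0 °C; separately 3, n-BuLi (2.1 equiv), THF, −78 °C; combine, −78 → 0 °C; aq NH4Cl; crude product kept on Et3N-deactivated silica only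
Reagents that add atoms: none
Why: Bromine–lithium exchange gives the C8 aryllithium, which adds 1,2 to the formyl group of the phenoxide (organolithium addition to a salicylaldehyde salt); the carbinol centre forms as an epimer mixture, which does not matter because it becomes trigonal in step 7.

Step 5
Reactants: 9 3,4-bis(benzyloxy)benzaldehyde
Product: 10 4-ethynyl-1,2-bis(benzyloxy)benzene
Conditions: dimethyl (1-diazo-2-oxopropyl)phosphonate (1.2 equiv), K2CO3, MeOH, rt
Reagents that add atoms: dimethyl (1-diazo-2-oxopropyl)phosphonate, CC(=O)C(=[N+]=[N-])P(=O)(OC)OC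
Why: Ohira–Bestmann (Seyferth–Gilbert) homologation converts the aryl aldehyde into the terminal alkyne under conditions that leave benzyl ethers alone.

Step 6
Reactants: 10 4-ethynyl-1,2-bis(benzyloxy)benzene
Product: 11 (Z)-2-[2-(3,4-bis(benzyloxy)phenyl)ethenyl]-4,4,5,5-tetramethyl-1,3,2-dioxaborolane
Conditions: pinacolborane (1.0 equiv; 10 at 1.2 equiv), [Rh(cod)Cl]2 (1.5 mol %), P(i-Pr)3 (6 mol %), Et3N, cyclohexane, rt
Reagents that add atoms: pinacolborane, CC1(C)OBOC1(C)C
Why: Rhodium–phosphine-catalysed formal trans-hydroboration of a terminal alkyne (through a rhodium vinylidene) places boron at the terminus cis to the aryl group, fixing the Z geometry that later becomes the 2,3-cis relation.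

Step 7
Reactants: 8 o-hydroxybenzhydrol; 11 (Z)-styrylboronate (3 equiv)
Product: 13 3-deoxy-3-(Bpin)-Bn4-epicatechin-(4β→8)-Bn4-epicatechin (boron cis to the C2 aryl group and trans to the C4 aryl group), via ortho-quinone methide 12 (not isolated)
Conditions: (R)-3,3'-bis(2,4,6-triisopropylphenyl)-1,1'-binaphthyl-2,2'-diyl N-triflylphosphoramide (10 mol %), 5 Å molecular sieves, toluene, −30 °C → rt
Reagents that add atoms: none
Why: Proposed new method: the chiral acid protonates the carbinol hydroxyl of 8, which leaves as water to give the hydrogen-bonded ortho-quinone methide 12 (O1=C8a–C4a=C4); 12 should undergo an inverse-electron-demand oxa-[4+2] cycloaddition with the Z alkene of 11, the boron-bearing carbon (C3, β to the dialkoxyphenyl ring) bonding to the methide carbon C4 while the benzylic carbon C2, whose developing positive charge is stabilised by the para-alkoxyaryl group and by C–B hyperconjugation, is captured by the methide oxygen. The closest known reaction type is the chiral N-triflylphosphoramide-catalysed [4+2] of o-hydroxybenzhydrol-derived ortho-quinone methides with styrenes, together with ortho-quinone methide cycloadditions of β-substituted styrenes such as anethole; an alkenylboronic ester as the 2π partner is the untested element. The pyran ring of unit C closes by a concerted but asynchronous hetero-Diels–Alder cycloaddition (C3–C4 leading, O1–C2 following). C2 and C3 become cis because the addition is suprafacial on the Z alkene; C4 becomes trans to boron because the uncongested approach keeps the aryl and boryl groups away from the twisted 2,6-dioxygenated aryl on C4 and the peri 5-benzyloxy group (exo on the E methide, equivalent to endo on the Z methide); the absolute sense is set by the chiral phosphoramide anion bound to the methide oxygen, the stereocentres of unit D being too remote to decide it. The step needs regioselectivity (C3 to C4, not C2 to C4), secured by the matched styrene/β-boryl polarisation, and chemoselectivity against alkenyl transfer and protodeboronation, secured by the weakly Lewis-acidic pinacol ester and by the molecular sieves, which take up the water released on ionisation.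

Step 8
Reactants: 13 3-boryl dimer
Product: 14 Bn4-epicatechin-(4β→8)-Bn4-epicatechin (octa-O-benzylprocyanidin B2; both 3-OH free)
Conditions: NaBO3·4H2O (5 equiv), THF/H2O 1:1, rt
Reagents that add atoms: sodium perborate, [Na+].[O-]B1OO1
Why: Perborate oxidation of the secondary alkyl pinacolboronate proceeds by 1,2-migration of carbon from boron to oxygen with retention, so the C3 hydroxyl should appear cis to the C2 aryl group (2R,3R) under conditions too mild to cleave the interflavan bond.

Step 9
Reactants: 15 (+)-catechin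
Product: 16 5,7,3',4'-tetra-O-benzyl-(+)-catechin (2R,3S)
Conditions: BnBr (4.4 equiv), K2CO3, DMF, 0 °C → rt, N2
Reagents that add atoms: benzyl bromide, BrCc1ccccc1
Why: Williamson benzylation of the four phenols only, as in step 1, with the 2,3-trans centres untouched.

Step 10
Reactants: 16 Bn4-catechin
Product: 17 8-bromo-5,7,3',4'-tetra-O-benzylcatechin
Conditions: NBS (1.0 equiv), CH2Cl2, −78 °C → rt
Reagents that add atoms: N-bromosuccinimide, O=C1CCC(=O)N1Br
Why: C8-selective electrophilic bromination as in step 2; the halogen later caps unit A against self-condensation.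

Step 11
Reactants: 17 8-bromo-Bn4-catechin
Product: 18 8-bromo-4β-(2-ethoxyethoxy)-5,7,3',4'-tetra-O-benzylcatechin
Conditions: DDQ (2 equiv), 2-ethoxyethanol (5 equiv), CH2Cl2, rt
Reagents that add atoms: 2-ethoxyethanol, CCOCCO
Why: DDQ abstracts hydride from the benzylic C4 (oxidative benzylic C–H etherification) and the alcohol traps the cation, taken to give the 3,4-cis (4β) ether as described for benzylated catechin; this centre is lost again on ionisation in step 13.

Step 12
Reactants: 18 C4 ether of unit A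
Product: 19 3-O-acetyl-8-bromo-4β-(2-ethoxyethoxy)-5,7,3',4'-tetra-O-benzylcatechin
Conditions: Ac2O, pyridine, DMAP (cat.), rt
Reagents that add atoms: acetic anhydride, CC(=O)OC(C)=O
Why: Standard acylation of the secondary alcohol installs the 3-acetate that acts as participating group in step 13.

Step 13
Reactants: 19 unit A electrophile; 3 8-bromo-Bn4-epicatechin (3 equiv, excess recovered)
Product: 20 3-O-acetyl-8-bromo-Bn4-catechin-(4α→6)-8-bromo-Bn4-epicatechin
Conditions: Me3SiOSO2CF3 (0.3 equiv), CH2Cl2, −78 → −30 °C; Et3N quench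
Reagents that add atoms: none
Why: Lewis-acid Friedel–Crafts flavanylation in which the 3-acetoxy group shields the β face through an acetoxonium ion so that the arene adds trans (4α), the C8 bromine of 3 leaves C6 as its only nucleophilic carbon (halo-capping), and the C8 bromine of 19 plus the excess of 3 suppress self-condensation.

Step 14
Reactants: 20 unit A–B dimer
Product: 21 3-O-acetyl-8-bromo-Bn4-catechin-(4α→6)-8-bromo-4β-(2-ethoxyethoxy)-Bn4-epicatechin
Conditions: DDQ (2 equiv), 2-ethoxyethanol (5 equiv), CH2Cl2, rt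
Reagents that add atoms: 2-ethoxyethanol, CCOCCO
Why: DDQ hydride abstraction should occur at the only benzylic methylene, C4 of unit B (the doubly benzylic C4–H of unit A is shielded), and the alcohol adds trans to the axial 3-OH to give the 4β ether.

Step 15
Reactants: 21 dimeric electrophile; 14 octa-O-benzylprocyanidin B2 (3 equiv, excess recovered)
Product: 22 protected tetramer
Conditions: Me3SiOSO2CF3 (0.3 equiv), CH2Cl2, −78 → −40 °C; Et3N quench
Reagents that add atoms: none
Why: Lewis-acid Friedel–Crafts coupling in which the C4 cation of unit B is attacked by C8 of the upper unit of 14, its most nucleophilic uncapped position, from the face trans to the axial 3-OH (4β), while both phloroglucinol rings of the electrophile are bromine-capped and cannot self-condense.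

Step 16
Reactants: 22 protected tetramer
Product: 23 deacetylated tetramer (all 3-OH free)
Conditions: NaOMe (0.3 equiv), MeOH/THF 1:1, rt → 40 °C
Reagents that add atoms: none
Why: Zemplén-type transesterification removes the 3-acetate while benzyl ethers and aryl bromides are inert, so no base treatment of the free polyphenol is needed later.

Step 17
Reactants: 23 deacetylated tetramer
Product: 24 CNP0228086.1
Conditions: H2 (1 atm), Pd(OH)2/C, Et3N (2.5 equiv), THF/MeOH/H2O, rt; filtration, lyophilisation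
Reagents that add atoms: none
Why: Hydrogenolysis over Pd(OH)2/C cleaves all sixteen benzyl ethers and hydrodehalogenates both aryl bromides, Et3N scavenging HBr so that the acid-labile interflavan bonds are kept; no stereocentre is touched.

**Compound list**

1 | (−)-epicatechin | Oc1cc(O)c2c(c1)O[C@H](c1ccc(O)c(O)c1)[C@H](O)C2 | starting material
2 | 5,7,3',4'-tetra-O-benzylepicatechin | c7ccccc7COc1cc(OCc7ccccc7)c2c(c1)O[C@H](c1ccc(OCc7ccccc7)c(OCc7ccccc7)c1)[C@H](O)C2 | intermediate
3 | 8-bromo-5,7,3',4'-tetra-O-benzylepicatechin | c7ccccc7COc1cc(OCc7ccccc7)c2c(c1Br)O[C@H](c1ccc(OCc7ccccc7)c(OCc7ccccc7)c1)[C@H](O)C2 | intermediate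
4 | 2,4,6-trihydroxybenzaldehyde | O=Cc1c(O)cc(O)cc1O | starting material
5 | 4,6-bis(benzyloxy)-2-hydroxybenzaldehyde | O=Cc1c(O)cc(OCc7ccccc7)cc1OCc7ccccc7 | intermediate
6 | sodium 3,5-bis(benzyloxy)-2-formylphenoxide | [Na+].[O-]c1cc(OCc7ccccc7)cc(OCc7ccccc7)c1C=O | intermediate
7 | 8-lithio-5,7,3',4'-tetra-O-benzylepicatechin lithium 3-alkoxide | [Li]c1c(OCc7ccccc7)cc(OCc7ccccc7)c2c1O[C@H](c1ccc(OCc7ccccc7)c(OCc7ccccc7)c1)[C@H](O[Li])C2 | intermediate
8 | [4,6-bis(benzyloxy)-2-hydroxyphenyl](Bn4-epicatechin-8-yl)methanol, carbinol epimers | OC(c1c(O)cc(OCc7ccccc7)cc1OCc7ccccc7)c1c(OCc7ccccc7)cc(OCc7ccccc7)c2c1O[C@H](c1ccc(OCc7ccccc7)c(OCc7ccccc7)c1)[C@H](O)C2 | intermediate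
9 | 3,4-bis(benzyloxy)benzaldehyde | O=Cc1ccc(OCc7ccccc7)c(OCc7ccccc7)c1 | starting material
10 | 4-ethynyl-1,2-bis(benzyloxy)benzene | C#Cc1ccc(OCc7ccccc7)c(OCc7ccccc7)c1 | intermediate
11 | (Z)-2-[2-(3,4-bis(benzyloxy)phenyl)ethenyl]-4,4,5,5-tetramethyl-1,3,2-dioxaborolane | CC1(C)OB(/C=C\c2ccc(OCc7ccccc7)c(OCc7ccccc7)c2)OC1(C)C | intermediate
12 | ortho-quinone methide: 3,5-bis(benzyloxy)-6-[(Bn4-epicatechin-8-yl)methylidene]cyclohexa-2,4-dienone (alkene geometry open) | O=C1C=C(OCc7ccccc7)C=C(OCc7ccccc7)C1=Cc1c(OCc7ccccc7)cc(OCc7ccccc7)c2c1O[C@H](c1ccc(OCc7ccccc7)c(OCc7ccccc7)c1)[C@H](O)C2 | intermediate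
13 | 3-deoxy-3-(Bpin)-Bn4-epicatechin-(4β→8)-Bn4-epicatechin (2,3-cis, 3,4-trans) | c1c(OCc7ccccc7)cc(OCc7ccccc7)c3c1O[C@H](c1ccc(OCc7ccccc7)c(OCc7ccccc7)c1)[C@H](B5OC(C)(C)C(C)(C)O5)[C@H]3c1c(OCc7ccccc7)cc(OCc7ccccc7)c3c1O[C@H](c1ccc(OCc7ccccc7)c(OCc7ccccc7)c1)[C@H](O)C3 | intermediate
14 | Bn4-epicatechin-(4β→8)-Bn4-epicatechin (octa-O-benzylprocyanidin B2) | c1c(OCc7ccccc7)cc(OCc7ccccc7)c3c1O[C@H](c1ccc(OCc7ccccc7)c(OCc7ccccc7)c1)[C@H](O)[C@H]3c1c(OCc7ccccc7)cc(OCc7ccccc7)c3c1O[C@H](c1ccc(OCc7ccccc7)c(OCc7ccccc7)c1)[C@H](O)C3 | intermediate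
15 | (+)-catechin | Oc1cc(O)c2c(c1)O[C@H](c1ccc(O)c(O)c1)[C@@H](O)C2 | starting material
16 | 5,7,3',4'-tetra-O-benzylcatechin | c7ccccc7COc1cc(OCc7ccccc7)c2c(c1)O[C@H](c1ccc(OCc7ccccc7)c(OCc7ccccc7)c1)[C@@H](O)C2 | intermediate
17 | 8-bromo-5,7,3',4'-tetra-O-benzylcatechin | c7ccccc7COc1cc(OCc7ccccc7)c2c(c1Br)O[C@H](c1ccc(OCc7ccccc7)c(OCc7ccccc7)c1)[C@@H](O)C2 | intermediate
18 | 8-bromo-4β-(2-ethoxyethoxy)-5,7,3',4'-tetra-O-benzylcatechin | c7ccccc7COc1cc(OCc7ccccc7)c2c(c1Br)O[C@H](c1ccc(OCc7ccccc7)c(OCc7ccccc7)c1)[C@@H](O)[C@H]2OCCOCC | intermediate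
19 | 3-O-acetyl-8-bromo-4β-(2-ethoxyethoxy)-5,7,3',4'-tetra-O-benzylcatechin | c7ccccc7COc1cc(OCc7ccccc7)c2c(c1Br)O[C@H](c1ccc(OCc7ccccc7)c(OCc7ccccc7)c1)[C@@H](OC(C)=O)[C@H]2OCCOCC | intermediate
20 | 3-O-acetyl-8-bromo-Bn4-catechin-(4α→6)-8-bromo-Bn4-epicatechin | c7ccccc7COc1cc(OCc7ccccc7)c2c(c1Br)O[C@H](c1ccc(OCc7ccccc7)c(OCc7ccccc7)c1)[C@@H](OC(C)=O)[C@@H]2c1c(OCc7ccccc7)c(Br)c2c(c1OCc7ccccc7)C[C@@H](O)[C@@H](c1ccc(OCc7ccccc7)c(OCc7ccccc7)c1)O2 | intermediate
21 | 3-O-acetyl-8-bromo-Bn4-catechin-(4α→6)-8-bromo-4β-(2-ethoxyethoxy)-Bn4-epicatechin | c7ccccc7COc1cc(OCc7ccccc7)c2c(c1Br)O[C@H](c1ccc(OCc7ccccc7)c(OCc7ccccc7)c1)[C@@H](OC(C)=O)[C@@H]2c1c(OCc7ccccc7)c(Br)c2c(c1OCc7ccccc7)[C@H](OCCOCC)[C@@H](O)[C@@H](c1ccc(OCc7ccccc7)c(OCc7ccccc7)c1)O2 | intermediate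
22 | protected tetramer | c7ccccc7COc1cc(OCc7ccccc7)c2c(c1Br)O[C@H](c1ccc(OCc7ccccc7)c(OCc7ccccc7)c1)[C@@H](OC(C)=O)[C@@H]2c1c(OCc7ccccc7)c(Br)c2c(c1OCc7ccccc7)[C@H](c1c(OCc7ccccc7)cc(OCc7ccccc7)c3c1O[C@H](c1ccc(OCc7ccccc7)c(OCc7ccccc7)c1)[C@H](O)[C@H]3c1c(OCc7ccccc7)cc(OCc7ccccc7)c3c1O[C@H](c1ccc(OCc7ccccc7)c(OCc7ccccc7)c1)[C@H](O)C3)[C@@H](O)[C@@H](c1ccc(OCc7ccccc7)c(OCc7ccccc7)c1)O2 | intermediate
23 | deacetylated tetramer | c7ccccc7COc1cc(OCc7ccccc7)c2c(c1Br)O[C@H](c1ccc(OCc7ccccc7)c(OCc7ccccc7)c1)[C@@H](O)[C@@H]2c1c(OCc7ccccc7)c(Br)c2c(c1OCc7ccccc7)[C@H](c1c(OCc7ccccc7)cc(OCc7ccccc7)c3c1O[C@H](c1ccc(OCc7ccccc7)c(OCc7ccccc7)c1)[C@H](O)[C@H]3c1c(OCc7ccccc7)cc(OCc7ccccc7)c3c1O[C@H](c1ccc(OCc7ccccc7)c(OCc7ccccc7)c1)[C@H](O)C3)[C@@H](O)[C@@H](c1ccc(OCc7ccccc7)c(OCc7ccccc7)c1)O2 | intermediate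
24 | CNP0228086.1 | Oc1cc(O)c2c(c1)O[C@H](c1ccc(O)c(O)c1)[C@@H](O)[C@@H]2c1c(O)cc2c(c1O)[C@H](c1c(O)cc(O)c3c1O[C@H](c1ccc(O)c(O)c1)[C@H](O)[C@H]3c1c(O)cc(O)c3c1O[C@H](c1ccc(O)c(O)c1)[C@H](O)C3)[C@@H](O)[C@@H](c1ccc(O)c(O)c1)O2 | target

**Summary**

Total step count: 17. Longest linear sequence: 9 steps (steps 9–17, from (+)-catechin); the epicatechin line runs 8 steps (1, 2, 4, 7, 8, 15, 16, 17).

**Steps most likely to fail**

1. Step 7. The strongly stabilised, crowded quinone methide may be captured too slowly by the weakly nucleophilic Z alkenylboronate, so that it dimerises or re-adds water. The exo and facial preferences may erode in a mismatched catalyst–substrate pair, and the β-aryloxy boronate may undergo β-elimination with ring opening. The fallback uses known chemistry, sets out from compound 2 and comes back at compound 14. Benzylic oxidation of 2 with DDQ and 2-ethoxyethanol in CH2Cl2 should give 4β-(2-ethoxyethoxy)-5,7,3',4'-tetra-O-benzylepicatechin F1. F1 is then condensed with an excess of 2 (Me3SiOSO2CF3, CH2Cl2, −78 °C); C8 of 2 attacks the C4 cation trans to the axial 3-OH, giving 14 directly. Steps 3 to 8 then fall away.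

2. Step 15. The C4 cation of unit B is flanked by the 5-benzyloxy group and by unit A on C6, so it may collapse back to the ether or be attacked through C6 instead of C8 of the nucleophile. On warming the hard Lewis acid may also cleave the interflavan bonds already present. The fallback sets out from compound 21 and comes back at compound 22. Exchange of the C4 ether with 2,6-dimethylbenzenethiol (BF3·OEt2, CH2Cl2, −78 °C) should give the 4β-(2,6-dimethylphenylthio) dimer F2, a stable electrophile precursor. F2 is then ionised in the presence of 14 by the soft, thiophilic salt AgOSO2CF3 with 2,6-di-tert-butyl-4-methylpyridine (CH2Cl2, −40 → 0 °C). This separates activation of the leaving group from hard Lewis acidity and should give 22.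

3. Step 4. The hindered 2,6-dioxygenated aryllithium may add only slowly to the electron-rich phenoxide aldehyde, with proton transfer competing, and the very acid-sensitive benzhydrol may ionise during isolation. The fallback reverses the polarity; it sets out from compound 3 and comes back at compound 8. The lithio species 7, made as in step 4, is quenched with DMF to give 8-formyl-5,7,3',4'-tetra-O-benzylepicatechin F3. Commercial 3,5-bis(benzyloxy)phenol is converted with EtMgBr into bromomagnesium 3,5-bis(benzyloxy)phenoxide F4. F4 is combined with F3 in toluene at rt; ortho-specific hydroxyalkylation through the magnesium-chelated six-membered transition state should give 8.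

Further compounds
F1 | step 7 | 4β-(2-ethoxyethoxy)-5,7,3',4'-tetra-O-benzylepicatechin | c7ccccc7COc1cc(OCc7ccccc7)c2c(c1)O[C@H](c1ccc(OCc7ccccc7)c(OCc7ccccc7)c1)[C@H](O)[C@H]2OCCOCC
F2 | step 15 | 3-O-acetyl-8-bromo-Bn4-catechin-(4α→6)-8-bromo-4β-(2,6-dimethylphenylthio)-Bn4-epicatechin | c7ccccc7COc1cc(OCc7ccccc7)c2c(c1Br)O[C@H](c1ccc(OCc7ccccc7)c(OCc7ccccc7)c1)[C@@H](OC(C)=O)[C@@H]2c1c(OCc7ccccc7)c(Br)c2c(c1OCc7ccccc7)[C@H](Sc1c(C)cccc1C)[C@@H](O)[C@@H](c1ccc(OCc7ccccc7)c(OCc7ccccc7)c1)O2
F3 | step 4 | 8-formyl-5,7,3',4'-tetra-O-benzylepicatechin | O=Cc1c(OCc7ccccc7)cc(OCc7ccccc7)c2c1O[C@H](c1ccc(OCc7ccccc7)c(OCc7ccccc7)c1)[C@H](O)C2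
F4 | step 4 | bromomagnesium 3,5-bis(benzyloxy)phenoxide | Br[Mg]Oc1cc(OCc7ccccc7)cc(OCc7ccccc7)c1
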